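**Retrosynthetic overview**

- The strategy rests on ring C (O1, C2, C3, C4, C4a, C8a): the 3-hydroxy-4-pyranone is the enol of a 2-aryl-chromane-3,4-dione, so its C3–C4 bond joins two carbonyl-level carbons. Ring C is closed last by a carbene-catalysed acyloin-type union of the ring A aldehyde carbon (C4, acyl anion) with C3 held as a methyl ester.
- The precursor is cut at O1–C2: a hindered ring A salicylaldehyde is O-alkylated with the alpha-bromo ester of the chromenyl mandelate.
- Ring A piece: 2,4,6-trihydroxybenzaldehyde, 4-O-prenyl ether, aromatic Claisen rearrangement while C3 and C5 are equivalent and the para carbon is blocked by CHO, then selective bis-MOM protection.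
- Ring B piece: 3,4-dihydroxybenzaldehyde, 4-O-(1,1-dimethylpropargyl) ether, thermal cyclisation to the 2,2-dimethylpyran ring, then one-carbon extension of CHO with bromoform to the mandelate and its bromide.
- Ring order: dimethylpyran ring of the chromene first (step 6), ring C in the key step (step 11), MOM removal last.

Key step: step 11

Remark on the chemistry: C3 is carried as a methyl ester and only C4 as an aldehyde, because a carbene adduct formed at a C3 aldehyde would have the O1 aryloxide on the neighbouring carbon C2 and would expel it (internal redox to an aryl ester) instead of closing the ring; with the ester the acyl anion can form only at C4 and the 3,4-dione level is reached without a separate oxidation. All compounds with a stereocentre are racemic; the target has none.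

**Route**

Step 1
Reactants: 1 2,4,6-trihydroxybenzaldehyde; 2 1-bromo-3-methylbut-2-ene
Product: 3 2,6-dihydroxy-4-[(3-methylbut-2-en-1-yl)oxy]benzaldehyde
Conditions: KHCO3 (1.5 equiv), DMF, rt
Reagents that add atoms: none
Why: Williamson etherification; the 4-OH, para to the formyl group and not hydrogen-bonded to it, is the most acidic phenol and the only one ionised by hydrogencarbonate, so the allylic bromide should be displaced at O4.

Step 2
Reactants: 3 2,6-dihydroxy-4-[(3-methylbut-2-en-1-yl)oxy]benzaldehyde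
Product: 5 2,4,6-trihydroxy-3-(2-methylbut-3-en-2-yl)benzaldehyde, via ortho-dienone 4 (not isolated)
Conditions: N,N-diethylaniline, 185 °C, argon
Reagents that add atoms: none
Why: Aromatic Claisen rearrangement ([3,3] shift with allyl inversion) to one of the two equivalent ortho carbons; the para carbon bears the formyl group, so no para (Claisen–Cope) product can form and the dienone enolises to the 1,1-dimethylallyl phenol.

Step 3
Reactants: 5 2,4,6-trihydroxy-3-(2-methylbut-3-en-2-yl)benzaldehyde
Product: 6 2-hydroxy-4,6-bis(methoxymethoxy)-3-(2-methylbut-3-en-2-yl)benzaldehyde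
Conditions: MOMCl (2.2 equiv), iPr2NEt (3 equiv), CH2Cl2, 0 °C to rt
Reagents that add atoms: chloromethyl methyl ether (MOMCl), COCCl
Why: Phenol O-alkylation to MOM acetals; the non-chelated 4-OH and the unhindered chelated 6-OH should react, while the 2-OH, chelated to the aldehyde and flanked by the quaternary carbon, should be left free.

Step 4
Reactants: 7 3,4-dihydroxybenzaldehyde; 8 3-chloro-3-methylbut-1-yne
Product: 9 3-hydroxy-4-[(2-methylbut-3-yn-2-yl)oxy]benzaldehyde
Conditions: K2CO3 (1.1 equiv), KI (0.2 equiv), acetone, reflux, argon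
Reagents that add atoms: none
Why: Regioselective O-alkylation of protocatechualdehyde; the 4-OH para to the formyl group is far more acidic than the 3-OH, so one equivalent of base should direct the tertiary propargylic chloride to O4.

Step 5
Reactants: 9 3-hydroxy-4-[(2-methylbut-3-yn-2-yl)oxy]benzaldehyde
Product: 10 3-(methoxymethoxy)-4-[(2-methylbut-3-yn-2-yl)oxy]benzaldehyde
Conditions: MOMCl (1.3 equiv), iPr2NEt (2 equiv), CH2Cl2, 0 °C to rt
Reagents that add atoms: chloromethyl methyl ether (MOMCl), COCCl
Why: MOM acetal formation on the remaining phenol, so that no free hydroxyl is present in the thermal step and the later 8-OH of the chromene stays masked to the end.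

Step 6
Reactants: 10 3-(methoxymethoxy)-4-[(2-methylbut-3-yn-2-yl)oxy]benzaldehyde
Product: 13 8-(methoxymethoxy)-2,2-dimethyl-2H-chromene-6-carbaldehyde, via allenylphenol 11 (not isolated), via ortho-quinone methide 12 (not isolated)
Conditions: N,N-diethylaniline, 180 °C, argon
Reagents that add atoms: none
Why: Propargyl Claisen rearrangement to the only free ortho carbon, enolisation, 1,5-hydrogen shift and oxa-6π electrocyclisation, the standard thermal route from aryl 1,1-dimethylpropargyl ethers to 2,2-dimethylchromenes; no stereocentre is formed.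

Step 7
Reactants: 13 8-(methoxymethoxy)-2,2-dimethyl-2H-chromene-6-carbaldehyde; 14 bromoform
Product: 16 2-hydroxy-2-[8-(methoxymethoxy)-2,2-dimethyl-2H-chromen-6-yl]acetic acid (racemic), via tribromomethyl carbinol 15 (not isolated)
Conditions: KOH (5 equiv), LiCl (2 equiv), dioxane/H2O 1:1, 0 °C to rt; then 1 M HCl to pH 3, 0 °C
Reagents that add atoms: potassium hydroxide, [K+].[OH-]
Why: Jocic–Reeve-type homologation: tribromomethyl anion adds to the aldehyde, the carbinolate closes to a gem-dibromo epoxide, hydroxide opens it at the benzylic carbon and the acyl bromide is hydrolysed to the mandelic acid; the new stereocentre is formed racemic and is erased in step 11.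

Step 8
Reactants: 16 2-hydroxy-2-[8-(methoxymethoxy)-2,2-dimethyl-2H-chromen-6-yl]acetic acid
Product: 17 methyl 2-hydroxy-2-[8-(methoxymethoxy)-2,2-dimethyl-2H-chromen-6-yl]acetate (racemic)
Conditions: MeI (1.5 equiv), KHCO3 (2 equiv), DMF, rt
Reagents that add atoms: iodomethane (MeI), CI
Why: SN2 O-methylation of the carboxylate; hydrogencarbonate ionises the acid only, so the secondary alcohol should not be alkylated.

Step 9
Reactants: 17 methyl 2-hydroxy-2-[8-(methoxymethoxy)-2,2-dimethyl-2H-chromen-6-yl]acetate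
Product: 18 methyl 2-bromo-2-[8-(methoxymethoxy)-2,2-dimethyl-2H-chromen-6-yl]acetate (racemic)
Conditions: CBr4 (1.3 equiv), PPh3 (1.3 equiv), CH2Cl2, 0 °C
Reagents that add atoms: carbon tetrabromide, BrC(Br)(Br)Br
Why: Appel reaction of a benzylic alpha-hydroxy ester under neutral conditions that the MOM acetal and the chromene should tolerate; the bromide is used without storage.

Step 10
Reactants: 6 2-hydroxy-4,6-bis(methoxymethoxy)-3-(2-methylbut-3-en-2-yl)benzaldehyde; 18 methyl 2-bromo-2-[8-(methoxymethoxy)-2,2-dimethyl-2H-chromen-6-yl]acetate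
Product: 19 methyl 2-[2-formyl-3,5-bis(methoxymethoxy)-6-(2-methylbut-3-en-2-yl)phenoxy]-2-[8-(methoxymethoxy)-2,2-dimethyl-2H-chromen-6-yl]acetate (racemic)
Conditions: Cs2CO3 (1.5 equiv), DMF, 0 °C to rt, argon
Reagents that add atoms: none
Why: Williamson etherification forming O1–C2; the doubly activated (benzylic, alpha-carbonyl) bromide should be reactive enough for the hindered caesium phenoxide at room temperature, where base-induced aldol closure of the product is slow; the C2 centre is racemic and is erased in step 11.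

Step 11
Reactants: 19 methyl 2-[2-formyl-3,5-bis(methoxymethoxy)-6-(2-methylbut-3-en-2-yl)phenoxy]-2-[8-(methoxymethoxy)-2,2-dimethyl-2H-chromen-6-yl]acetate
Product: 21 3-hydroxy-5,7-bis(methoxymethoxy)-2-[8-(methoxymethoxy)-2,2-dimethyl-2H-chromen-6-yl]-8-(2-methylbut-3-en-2-yl)-4H-chromen-4-one, via chromane-3,4-dione 20 (not isolated)
Conditions: 3-benzyl-5-(2-hydroxyethyl)-4-methylthiazolium chloride (30 mol %), DBU (1.5 equiv), 4 Å MS, degassed THF (0.05 M), 60 °C, argon
Reagents that add atoms: none
Why: Proposed new method: the thiazol-2-ylidene adds to the only aldehyde present (C4 on ring A), proton transfer gives the Breslow enaminol, and this acyl anion equivalent attacks the methyl ester carbonyl (C3) to form the C3–C4 bond; loss of methoxide and of the carbene gives the 2-aryl-chromane-3,4-dione 20, which enolises through its acidic C2–H to the aromatic 3-hydroxy-4-pyranone. The closest known reaction types are the carbene-catalysed intramolecular aldehyde–ketone crossed benzoin that gives 3-hydroxychroman-4-ones and the intramolecular aldehyde–nitrile coupling that gives 3-aminochromones from 2-(cyanomethoxy)benzaldehydes; an ester as acceptor is the new element. Ring C closes in a 6-exo-trig mode at the ester carbonyl. No stereocentre survives, because the racemic C2 centre is erased by the enolisation, so nothing has to be controlled. The selectivity needed is that the acyl anion forms at C4 and never next to the aryloxy-bearing C2; this is secured by the ester at C3, which the carbene cannot turn into an acyl anion, and the more nucleophilic thiazolium-derived enaminol is chosen because an ester is a weak acceptor. The competing base-induced 5-exo aldol of the C2 ester enolate onto the aldehyde cannot dehydrate at the quaternary C2 and is reversible, whereas flavonol formation is not, so material should funnel to 21; oxygen is excluded because flavonolate anions are oxygenated in air.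

Step 12
Reactants: 21 3-hydroxy-5,7-bis(methoxymethoxy)-2-[8-(methoxymethoxy)-2,2-dimethyl-2H-chromen-6-yl]-8-(2-methylbut-3-en-2-yl)-4H-chromen-4-one
Product: 22 Broussonol A, 3,5,7-trihydroxy-2-(8-hydroxy-2,2-dimethyl-2H-chromen-6-yl)-8-(2-methylbut-3-en-2-yl)-4H-chromen-4-one
Conditions: HCl (1.25 M in MeOH), MeOH/THF 1:1, 40 °C
Reagents that add atoms: none
Why: Acid-catalysed acetal exchange removes the three MOM groups with methanol as formaldehyde acceptor; the conditions should be too mild to protonate the monosubstituted alkene of the 1,1-dimethylallyl group or the chromene, and the target has no stereocentre.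

**Compound list**

1 | 2,4,6-trihydroxybenzaldehyde | O=Cc1c(O)cc(O)cc1O | starting material
2 | 1-bromo-3-methylbut-2-ene | CC(C)=CCBr | starting material
3 | 2,6-dihydroxy-4-[(3-methylbut-2-en-1-yl)oxy]benzaldehyde | O=Cc1c(O)cc(OCC=C(C)C)cc1O | intermediate
4 | 2,6-dihydroxy-3-(2-methylbut-3-en-2-yl)-4-oxocyclohexa-1,5-diene-1-carbaldehyde (ortho-dienone, racemic) | O=CC1=C(O)C(C(C)(C)C=C)C(=O)C=C1O | intermediate (not isolated)
5 | 2,4,6-trihydroxy-3-(2-methylbut-3-en-2-yl)benzaldehyde | C=CC(C)(C)c1c(O)cc(O)c(C=O)c1O | intermediate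
6 | 2-hydroxy-4,6-bis(methoxymethoxy)-3-(2-methylbut-3-en-2-yl)benzaldehyde | C=CC(C)(C)c1c(OCOC)cc(OCOC)c(C=O)c1O | intermediate
7 | 3,4-dihydroxybenzaldehyde | O=Cc1ccc(O)c(O)c1 | starting material
8 | 3-chloro-3-methylbut-1-yne | C#CC(C)(C)Cl | starting material
9 | 3-hydroxy-4-[(2-methylbut-3-yn-2-yl)oxy]benzaldehyde | O=Cc1ccc(OC(C)(C)C#C)c(O)c1 | intermediate
10 | 3-(methoxymethoxy)-4-[(2-methylbut-3-yn-2-yl)oxy]benzaldehyde | O=Cc1ccc(OC(C)(C)C#C)c(OCOC)c1 | intermediate
11 | 4-hydroxy-3-(methoxymethoxy)-5-(3-methylbuta-1,2-dien-1-yl)benzaldehyde (allenylphenol) | O=Cc1cc(OCOC)c(O)c(C=C=C(C)C)c1 | intermediate (not isolated)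
12 | 5-(methoxymethoxy)-3-(3-methylbut-2-en-1-ylidene)-4-oxocyclohexa-1,5-diene-1-carbaldehyde (ortho-quinone methide) | O=CC1=CC(=CC=C(C)C)C(=O)C(OCOC)=C1 | intermediate (not isolated)
13 | 8-(methoxymethoxy)-2,2-dimethyl-2H-chromene-6-carbaldehyde | O=Cc1cc(OCOC)c2c(c1)C=CC(C)(C)O2 | intermediate
14 | bromoform | BrC(Br)Br | starting material
15 | 2,2,2-tribromo-1-[8-(methoxymethoxy)-2,2-dimethyl-2H-chromen-6-yl]ethan-1-ol (racemic) | OC(c1cc(OCOC)c2c(c1)C=CC(C)(C)O2)C(Br)(Br)Br | intermediate (not isolated)
16 | 2-hydroxy-2-[8-(methoxymethoxy)-2,2-dimethyl-2H-chromen-6-yl]acetic acid (racemic) | OC(C(=O)O)c1cc(OCOC)c2c(c1)C=CC(C)(C)O2 | intermediate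
17 | methyl 2-hydroxy-2-[8-(methoxymethoxy)-2,2-dimethyl-2H-chromen-6-yl]acetate (racemic) | COC(=O)C(O)c1cc(OCOC)c2c(c1)C=CC(C)(C)O2 | intermediate
18 | methyl 2-bromo-2-[8-(methoxymethoxy)-2,2-dimethyl-2H-chromen-6-yl]acetate (racemic) | COC(=O)C(Br)c1cc(OCOC)c2c(c1)C=CC(C)(C)O2 | intermediate
19 | methyl 2-[2-formyl-3,5-bis(methoxymethoxy)-6-(2-methylbut-3-en-2-yl)phenoxy]-2-[8-(methoxymethoxy)-2,2-dimethyl-2H-chromen-6-yl]acetate (racemic) | C=CC(C)(C)c1c(OCOC)cc(OCOC)c(C=O)c1OC(C(=O)OC)c1cc(OCOC)c2c(c1)C=CC(C)(C)O2 | intermediate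
20 | 5,7-bis(methoxymethoxy)-2-[8-(methoxymethoxy)-2,2-dimethyl-2H-chromen-6-yl]-8-(2-methylbut-3-en-2-yl)chromane-3,4-dione (racemic) | C=CC(C)(C)c1c(OCOC)cc(OCOC)c2c1OC(c1cc(OCOC)c3c(c1)C=CC(C)(C)O3)C(=O)C2=O | intermediate (not isolated)
21 | 3-hydroxy-5,7-bis(methoxymethoxy)-2-[8-(methoxymethoxy)-2,2-dimethyl-2H-chromen-6-yl]-8-(2-methylbut-3-en-2-yl)-4H-chromen-4-one | C=CC(C)(C)c1c(OCOC)cc(OCOC)c2c(=O)c(O)c(-c3cc(OCOC)c4c(c3)C=CC(C)(C)O4)oc12 | intermediate
22 | Broussonol A, 3,5,7-trihydroxy-2-(8-hydroxy-2,2-dimethyl-2H-chromen-6-yl)-8-(2-methylbut-3-en-2-yl)-4H-chromen-4-one | C=CC(C)(C)c1c(O)cc(O)c2c(=O)c(O)c(-c3cc(O)c4c(c3)C=CC(C)(C)O4)oc12 | target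

**Step count and risks**

Total steps: 12. Longest linear sequence: 9 steps (steps 4 to 12, from 7 to 22); the ring A branch (steps 1 to 3) joins at step 10.

Steps most likely to fail:

1. Step 11 (Proposed new method). The carbene may fail to engage the electron-rich aldehyde flanked by two ortho oxygens, or acyl transfer from the enaminol to the ester may be slower than base-induced five-membered aldol closure and decomposition of the substrate. The fallback uses known flavone chemistry, sets out from 6 (with 13 as partner) and returns at 21. Addition of MeMgBr (THF, 0 °C) to the aldehyde of 6 would give 1-[2-hydroxy-4,6-bis(methoxymethoxy)-3-(2-methylbut-3-en-2-yl)phenyl]ethan-1-ol F1. Oxidation with MnO2 (CH2Cl2) would give the acetophenone 1-[2-hydroxy-4,6-bis(methoxymethoxy)-3-(2-methylbut-3-en-2-yl)phenyl]ethan-1-one F2. Claisen–Schmidt condensation with 13 (KOH, EtOH) would give the 2'-hydroxychalcone F3. Oxa-Michael closure (NaOAc, EtOH, reflux) would give the flavanone F4, and dehydrogenation (DDQ, dioxane, 80 °C) the flavone F5. Lithiation at C3 (LDA, THF, −78 °C), trapping with B(OMe)3 and oxidation (H2O2, AcOH) would then give 21.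

2. Step 10. Displacement at the chelated, doubly ortho-substituted phenoxide may be so slow that self-condensation or solvolysis of the bromo ester, or aldol closure of the product, takes over. The fallback replaces SN2 by carbenoid O–H insertion, sets out from 17 (with 6) and returns at 19. Dess–Martin oxidation of 17 would give the aryl glyoxylate methyl 2-[8-(methoxymethoxy)-2,2-dimethyl-2H-chromen-6-yl]-2-oxoacetate F6. Condensation with TsNHNH2 (MeOH) would give the tosylhydrazone F7, and DBU (CH2Cl2) the aryldiazoacetate F8. Slow addition of F8 to 6 and Rh2(OAc)4 (1 mol %) in CH2Cl2 should insert the carbenoid into the phenolic O–H, which is little affected by steric hindrance, to give 19.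

3. Step 2. At the temperature of the rearrangement the product may react further (addition of a flanking hydroxyl to the new alkene, abnormal Claisen isomerisation), or the prenyl ether may be cleaved before it rearranges. The fallback masks the two chelated phenols during the rearrangement, sets out from 3 and returns at 5. Silylation (TBSCl, imidazole, DMF) would give 2,6-bis[(tert-butyldimethylsilyl)oxy]-4-[(3-methylbut-2-en-1-yl)oxy]benzaldehyde F9. Rearrangement (N,N-diethylaniline, 180 °C) would give 2,6-bis[(tert-butyldimethylsilyl)oxy]-4-hydroxy-3-(2-methylbut-3-en-2-yl)benzaldehyde F10, in which only one free phenol flanks the new group. TBAF (THF, 0 °C) would then give 5.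

**Further compounds**

F1 | step 11 | 1-[2-hydroxy-4,6-bis(methoxymethoxy)-3-(2-methylbut-3-en-2-yl)phenyl]ethan-1-ol (racemic) | C=CC(C)(C)c1c(OCOC)cc(OCOC)c(C(C)O)c1O
F2 | step 11 | 1-[2-hydroxy-4,6-bis(methoxymethoxy)-3-(2-methylbut-3-en-2-yl)phenyl]ethan-1-one | C=CC(C)(C)c1c(OCOC)cc(OCOC)c(C(C)=O)c1O
F3 | step 11 | (E)-1-[2-hydroxy-4,6-bis(methoxymethoxy)-3-(2-methylbut-3-en-2-yl)phenyl]-3-[8-(methoxymethoxy)-2,2-dimethyl-2H-chromen-6-yl]prop-2-en-1-one | C=CC(C)(C)c1c(OCOC)cc(OCOC)c(C(=O)/C=C/c2cc(OCOC)c3c(c2)C=CC(C)(C)O3)c1O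
F4 | step 11 | 5,7-bis(methoxymethoxy)-2-[8-(methoxymethoxy)-2,2-dimethyl-2H-chromen-6-yl]-8-(2-methylbut-3-en-2-yl)chroman-4-one (racemic) | C=CC(C)(C)c1c(OCOC)cc(OCOC)c2c1OC(c1cc(OCOC)c3c(c1)C=CC(C)(C)O3)CC2=O
F5 | step 11 | 5,7-bis(methoxymethoxy)-2-[8-(methoxymethoxy)-2,2-dimethyl-2H-chromen-6-yl]-8-(2-methylbut-3-en-2-yl)-4H-chromen-4-one | C=CC(C)(C)c1c(OCOC)cc(OCOC)c2c(=O)cc(-c3cc(OCOC)c4c(c3)C=CC(C)(C)O4)oc12
F6 | step 10 | methyl 2-[8-(methoxymethoxy)-2,2-dimethyl-2H-chromen-6-yl]-2-oxoacetate | COC(=O)C(=O)c1cc(OCOC)c2c(c1)C=CC(C)(C)O2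
F7 | step 10 | methyl 2-[8-(methoxymethoxy)-2,2-dimethyl-2H-chromen-6-yl]-2-[2-(4-methylbenzenesulfonyl)hydrazinylidene]acetate | COC(=O)C(=NNS(=O)(=O)c1ccc(C)cc1)c1cc(OCOC)c2c(c1)C=CC(C)(C)O2
F8 | step 10 | methyl 2-diazo-2-[8-(methoxymethoxy)-2,2-dimethyl-2H-chromen-6-yl]acetate | COC(=O)C(=[N+]=[N-])c1cc(OCOC)c2c(c1)C=CC(C)(C)O2
F9 | step 2 | 2,6-bis[(tert-butyldimethylsilyl)oxy]-4-[(3-methylbut-2-en-1-yl)oxy]benzaldehyde | O=Cc1c(O[Si](C)(C)C(C)(C)C)cc(OCC=C(C)C)cc1O[Si](C)(C)C(C)(C)C
F10 | step 2 | 2,6-bis[(tert-butyldimethylsilyl)oxy]-4-hydroxy-3-(2-methylbut-3-en-2-yl)benzaldehyde | C=CC(C)(C)c1c(O)cc(O[Si](C)(C)C(C)(C)C)c(C=O)c1O[Si](C)(C)C(C)(C)C
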